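**Plan**

1. Retrosynthesis: the seven O–benzyl bonds are cut first (global hydrogenolysis). Then the C1–C2 bond of ring C is cut (rings lettered A to D from the 3,5-dihydroxyphenyl end), which opens ring C to an acyclic keto ester.
2. Enabling feature: ring C is a 2,5-bis(aryloxy)resorcinol, with free OH only at C2 and C6 and ether oxygens at C1 (to ring B) and C4 (to ring D). Its six carbons map onto a 5-oxohex-2-enoate: ester carbon and ketone become C2 and C6, the enol ether oxygen on chain C3 is the ring D oxygen, and chain C6 carries the ring B oxygen.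
3. Further cuts: chain C4–C5 (γ-acylation of an aryloxycrotonate dienolate by a Weinreb amide), the ring D O–C3 enol ether bond (phenol addition to methyl but-2-ynoate), the ring B O–CH2 bond (Williamson) and the ring A C–O bond of the A–B diaryl ether (Ullmann).
4. Forward: rings A, B and D enter as arenes, with the ring D phenol and the ring B phenol each revealed by Dakin oxidation. The ring D crotonate and the A–B Weinreb amide are joined, ring C is closed last, then all benzyl groups are removed.
5. Stereochemistry: the target is achiral and has no stereocentre. The only stereo element on the way, the (E) enol ether of the chain, is set under thermodynamic control in step 3 and vanishes on aromatization.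

Key step: step 11

Remark: 1,3,5-tris(benzyloxy)benzene, 3,4,5-trihydroxybenzaldehyde, 1,3-bis(benzyloxy)-5-bromobenzene, methyl but-2-ynoate and 2-chloro-N-methoxy-N-methylacetamide are taken as purchasable; a Weinreb amide is chosen as acyl donor so that the chain ketone is released only on quench.

**Route**

Step 1
Reactants: 1 1,3,5-tris(benzyloxy)benzene
Product: 3 2,4,6-tris(benzyloxy)benzaldehyde, via iminium chloride 2 (not isolated)
Conditions: POCl3, DMF, 0 °C to rt; then aq NaOH, 0 °C
Reagents that add atoms: N,N-dimethylformamide, CN(C)C=O (formyl carbon); water, O (carbonyl oxygen)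
Why: Vilsmeier–Haack formylation, in which the chloroiminium ion attacks one of the three equivalent, doubly activated ring positions of the phloroglucinol triether and hydrolysis of the iminium salt releases the aldehyde.

Step 2
Reactants: 3 2,4,6-tris(benzyloxy)benzaldehyde
Product: 5 2,4,6-tris(benzyloxy)phenol, via aryl formate 4 (not isolated)
Conditions: mCPBA, CH2Cl2, 0 °C to rt; aq NaHCO3 wash; then K2CO3 (0.2 equiv), MeOH, rt, under argon
Reagents that add atoms: 3-chloroperoxybenzoic acid (mCPBA), O=C(OO)c1cccc(Cl)c1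
Why: Baeyer–Villiger (Dakin-type) oxidation, in which the electron-rich trialkoxyaryl group migrates in the Criegee adduct to give the aryl formate, and catalytic methanolysis frees the phenol.

Step 3
Reactants: 5 2,4,6-tris(benzyloxy)phenol; 6 methyl but-2-ynoate
Product: 7 methyl (E)-3-[2,4,6-tris(benzyloxy)phenoxy]but-2-enoate
Conditions: K2CO3 (0.3 equiv), DMF, 80 °C, under argon
Reagents that add atoms: none
Why: Base-catalysed oxa-Michael addition of the phenoxide to the ynoate, where reversible phenoxide addition–elimination should equilibrate the adduct to the (E) isomer (aryloxy trans to ester), the more stable geometry of 3-alkoxycrotonates and the one needed for ring closure.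

Step 4
Reactants: 8 3,4,5-trihydroxybenzaldehyde
Product: 9 4-(allyloxy)-3,5-dihydroxybenzaldehyde
Conditions: allyl bromide (1.05 equiv), NaHCO3, NaI (cat.), DMF, 40 °C, under argon
Reagents that add atoms: allyl bromide, C=CCBr
Why: Williamson alkylation under weakly basic conditions, selective because the 4-OH para to the formyl group is the most acidic and the only one ionized by hydrogencarbonate, as in the para-selective alkylation known for 3,4-dihydroxybenzaldehyde and gallate esters.

Step 5
Reactants: 9 4-(allyloxy)-3,5-dihydroxybenzaldehyde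
Product: 10 4-(allyloxy)-3,5-bis(benzyloxy)benzaldehyde
Conditions: BnBr (2.5 equiv), K2CO3, DMF, rt to 50 °C
Reagents that add atoms: benzyl bromide, BrCc1ccccc1
Why: Williamson benzylation of the two remaining phenols, to which the aldehyde and the allyl ether are inert.

Step 6
Reactants: 10 4-(allyloxy)-3,5-bis(benzyloxy)benzaldehyde
Product: 11 3,5-bis(benzyloxy)-4-hydroxybenzaldehyde
Conditions: Pd(PPh3)4 (3 mol %), morpholine (3 equiv), THF, rt
Reagents that add atoms: none
Why: Tsuji–Trost deallylation, in which zerovalent palladium ionizes the allyl aryl ether to a π-allyl complex and the stabilized phenoxide while morpholine traps the allyl group; benzyl ethers and the aldehyde are untouched.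

Step 7
Reactants: 11 3,5-bis(benzyloxy)-4-hydroxybenzaldehyde; 12 1,3-bis(benzyloxy)-5-bromobenzene
Product: 13 3,5-bis(benzyloxy)-4-[3,5-bis(benzyloxy)phenoxy]benzaldehyde
Conditions: CuI (10 mol %), picolinic acid (20 mol %), K3PO4 (2 equiv), DMSO, 90 °C
Reagents that add atoms: none
Why: Ullmann-type copper-catalysed O-arylation under the picolinic acid conditions developed for 2,6-disubstituted phenols, helped by the aryl bromide being unhindered (both ortho positions are C–H).

Step 8
Reactants: 13 3,5-bis(benzyloxy)-4-[3,5-bis(benzyloxy)phenoxy]benzaldehyde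
Product: 15 3,5-bis(benzyloxy)-4-[3,5-bis(benzyloxy)phenoxy]phenol, via aryl formate 14 (not isolated)
Conditions: mCPBA, CH2Cl2, 0 °C to rt; aq NaHCO3 wash; then K2CO3 (0.2 equiv), MeOH, rt, under argon
Reagents that add atoms: 3-chloroperoxybenzoic acid (mCPBA), O=C(OO)c1cccc(Cl)c1
Why: Baeyer–Villiger (Dakin-type) oxidation, in which the aryl group activated by its para aryloxy oxygen migrates in preference to hydride (as 3,4,5-trialkoxybenzaldehydes are known to do), and methanolysis of the formate frees the ring B C4 phenol.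

Step 9
Reactants: 15 3,5-bis(benzyloxy)-4-[3,5-bis(benzyloxy)phenoxy]phenol; 16 2-chloro-N-methoxy-N-methylacetamide
Product: 17 2-{3,5-bis(benzyloxy)-4-[3,5-bis(benzyloxy)phenoxy]phenoxy}-N-methoxy-N-methylacetamide
Conditions: K2CO3 (2 equiv), NaI (0.1 equiv), DMF, 60 °C
Reagents that add atoms: none
Why: Williamson alkylation of an unhindered phenoxide by an α-chloro amide with iodide (Finkelstein) activation, which makes the hindered-looking ring B–O–CH2 bond without any arylation.

Step 10
Reactants: 7 methyl (E)-3-[2,4,6-tris(benzyloxy)phenoxy]but-2-enoate; 17 2-{3,5-bis(benzyloxy)-4-[3,5-bis(benzyloxy)phenoxy]phenoxy}-N-methoxy-N-methylacetamide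
Product: 20 methyl (E)-6-{3,5-bis(benzyloxy)-4-[3,5-bis(benzyloxy)phenoxy]phenoxy}-5-oxo-3-[2,4,6-tris(benzyloxy)phenoxy]hex-2-enoate, via lithium dienolate 18 (not isolated), via tetrahedral lithium adduct 19 (not isolated)
Conditions: 7 (1.2 equiv), LiN(iPr)2 (1.15 equiv), THF, −78 °C; then 17, −78 to −40 °C; AcOH, −78 °C
Reagents that add atoms: none
Why: Vinylogous Claisen acylation, in which the amide base removes a proton from the γ-methyl group lying cis to the ester and the lithium dienolate of a 3-alkoxycrotonate attacks carbonyl electrophiles through its γ-carbon (as in kavalactone syntheses), while the chelated Weinreb adduct 19 holds until the cold acidic quench so that over-addition, proton transfer from the acidic product and lactonization cannot occur in the basic medium and the (E) geometry is kept.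

Step 11
Reactants: 20 methyl (E)-6-{3,5-bis(benzyloxy)-4-[3,5-bis(benzyloxy)phenoxy]phenoxy}-5-oxo-3-[2,4,6-tris(benzyloxy)phenoxy]hex-2-enoate
Product: 22 2-{3,5-bis(benzyloxy)-4-[3,5-bis(benzyloxy)phenoxy]phenoxy}-5-[2,4,6-tris(benzyloxy)phenoxy]benzene-1,3-diol, via cyclohexenedione 21 (not isolated)
Conditions: KOtBu (3 equiv), THF (0.02 M), 0 °C to rt, under argon; then 1 M HCl, 0 °C
Reagents that add atoms: none
Why: tert-Butoxide deprotonates 20 reversibly at chain C4 and chain C6 (the tert-butanol formed shuttles protons), and the C6 enolate, flanked by the C5 ketone and the ring B aryloxy group, adds to the C1 ester carbon and expels methoxide, which creates the C1–C2 bond of ring C in an intramolecular Claisen (Dieckmann-type) condensation. The closest known reaction is the base-mediated cyclization of 3,5-dioxohexanoates and their 3-enol ethers to phloroglucinol and its monoethers. Ring C closes by a 6-exo-trig acyl substitution (enolexo with respect to the enolate) to dione 21, whose proton between the two carbonyl groups is lost at once, so that 21 tautomerizes irreversibly to the resorcinol (held as its potassium phenoxide) and drains the preceding equilibria. No stereocentre is formed; the (E) geometry of the C2=C3 enol ether, which holds the C4 chain cis to the ester, is what lets the two ends meet. The step needs carbon acylation from C6 to prevail over lactonization through the C5 enolate oxygen and over alkoxide exchange at C3: the hindered base in aprotic THF leaves only the one equivalent of released methoxide as a competing nucleophile, a 2-pyranone formed on the way is an enol lactone that alkoxide can reopen, and only the carbocyclic path ends in an aromatic ring. Because the C4 oxygen of ring C is already fixed as the ring D ether, the product carries exactly the two free hydroxyls at C2 and C6.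

Step 12
Reactants: 22 2-{3,5-bis(benzyloxy)-4-[3,5-bis(benzyloxy)phenoxy]phenoxy}-5-[2,4,6-tris(benzyloxy)phenoxy]benzene-1,3-diol
Product: 23 tetraphlorethol C
Conditions: H2 (1 atm), 10% Pd/C, THF–MeOH 1:1, rt
Reagents that add atoms: none
Why: Hydrogenolysis of the seven benzyl ethers over palladium, under which diaryl ether C–O bonds and the oxygenated rings are not reduced at one atmosphere and room temperature.

**Compound list**

1 | 1,3,5-tris(benzyloxy)benzene | c1(OCc2ccccc2)cc(OCc2ccccc2)cc(OCc2ccccc2)c1 | starting material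
2 | N-{[2,4,6-tris(benzyloxy)phenyl]methylidene}-N-methylmethanaminium chloride | C[N+](C)=Cc1c(OCc2ccccc2)cc(OCc2ccccc2)cc1OCc1ccccc1.[Cl-] | intermediate (not isolated)
3 | 2,4,6-tris(benzyloxy)benzaldehyde | O=Cc1c(OCc2ccccc2)cc(OCc2ccccc2)cc1OCc1ccccc1 | intermediate
4 | 2,4,6-tris(benzyloxy)phenyl formate | O=COc1c(OCc2ccccc2)cc(OCc2ccccc2)cc1OCc1ccccc1 | intermediate (not isolated)
5 | 2,4,6-tris(benzyloxy)phenol | Oc1c(OCc2ccccc2)cc(OCc2ccccc2)cc1OCc1ccccc1 | intermediate
6 | methyl but-2-ynoate | CC#CC(=O)OC | starting material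
7 | methyl (E)-3-[2,4,6-tris(benzyloxy)phenoxy]but-2-enoate | COC(=O)/C=C(\C)Oc1c(OCc2ccccc2)cc(OCc2ccccc2)cc1OCc1ccccc1 | intermediate
8 | 3,4,5-trihydroxybenzaldehyde | O=Cc1cc(O)c(O)c(O)c1 | starting material
9 | 4-(allyloxy)-3,5-dihydroxybenzaldehyde | O=Cc1cc(O)c(OCC=C)c(O)c1 | intermediate
10 | 4-(allyloxy)-3,5-bis(benzyloxy)benzaldehyde | O=Cc1cc(OCc2ccccc2)c(OCC=C)c(OCc2ccccc2)c1 | intermediate
11 | 3,5-bis(benzyloxy)-4-hydroxybenzaldehyde | O=Cc1cc(OCc2ccccc2)c(O)c(OCc2ccccc2)c1 | intermediate
12 | 1,3-bis(benzyloxy)-5-bromobenzene | Brc1cc(OCc2ccccc2)cc(OCc2ccccc2)c1 | starting material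
13 | 3,5-bis(benzyloxy)-4-[3,5-bis(benzyloxy)phenoxy]benzaldehyde | O=Cc1cc(OCc2ccccc2)c(Oc2cc(OCc3ccccc3)cc(OCc3ccccc3)c2)c(OCc2ccccc2)c1 | intermediate
14 | 3,5-bis(benzyloxy)-4-[3,5-bis(benzyloxy)phenoxy]phenyl formate | O=COc1cc(OCc2ccccc2)c(Oc2cc(OCc3ccccc3)cc(OCc3ccccc3)c2)c(OCc2ccccc2)c1 | intermediate (not isolated)
15 | 3,5-bis(benzyloxy)-4-[3,5-bis(benzyloxy)phenoxy]phenol | Oc1cc(OCc2ccccc2)c(Oc2cc(OCc3ccccc3)cc(OCc3ccccc3)c2)c(OCc2ccccc2)c1 | intermediate
16 | 2-chloro-N-methoxy-N-methylacetamide | CON(C)C(=O)CCl | starting material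
17 | 2-{3,5-bis(benzyloxy)-4-[3,5-bis(benzyloxy)phenoxy]phenoxy}-N-methoxy-N-methylacetamide | CON(C)C(=O)COc1cc(OCc2ccccc2)c(Oc2cc(OCc3ccccc3)cc(OCc3ccccc3)c2)c(OCc2ccccc2)c1 | intermediate
18 | lithium 1-methoxy-3-[2,4,6-tris(benzyloxy)phenoxy]buta-1,3-dien-1-olate (dienolate of 7, enolate geometry left open) | [Li+].[O-]C(OC)=CC(=C)Oc1c(OCc2ccccc2)cc(OCc2ccccc2)cc1OCc1ccccc1 | intermediate (not isolated)
19 | lithium salt of the tetrahedral adduct, methyl (E)-6-{3,5-bis(benzyloxy)-4-[3,5-bis(benzyloxy)phenoxy]phenoxy}-5-[methoxy(methyl)amino]-5-oxido-3-[2,4,6-tris(benzyloxy)phenoxy]hex-2-enoate (racemic at C5) | [Li+].COC(=O)/C=C(/Oc1c(OCc2ccccc2)cc(OCc2ccccc2)cc1OCc1ccccc1)CC([O-])(N(C)OC)COc1cc(OCc2ccccc2)c(Oc2cc(OCc3ccccc3)cc(OCc3ccccc3)c2)c(OCc2ccccc2)c1 | intermediate (not isolated)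
20 | methyl (E)-6-{3,5-bis(benzyloxy)-4-[3,5-bis(benzyloxy)phenoxy]phenoxy}-5-oxo-3-[2,4,6-tris(benzyloxy)phenoxy]hex-2-enoate | COC(=O)/C=C(/Oc1c(OCc2ccccc2)cc(OCc2ccccc2)cc1OCc1ccccc1)CC(=O)COc1cc(OCc2ccccc2)c(Oc2cc(OCc3ccccc3)cc(OCc3ccccc3)c2)c(OCc2ccccc2)c1 | intermediate
21 | 2-{3,5-bis(benzyloxy)-4-[3,5-bis(benzyloxy)phenoxy]phenoxy}-5-[2,4,6-tris(benzyloxy)phenoxy]cyclohex-4-ene-1,3-dione (racemic, transient) | O=C1C=C(Oc2c(OCc3ccccc3)cc(OCc3ccccc3)cc2OCc2ccccc2)CC(=O)C1Oc1cc(OCc2ccccc2)c(Oc2cc(OCc3ccccc3)cc(OCc3ccccc3)c2)c(OCc2ccccc2)c1 | intermediate (not isolated)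
22 | 2-{3,5-bis(benzyloxy)-4-[3,5-bis(benzyloxy)phenoxy]phenoxy}-5-[2,4,6-tris(benzyloxy)phenoxy]benzene-1,3-diol (hepta-O-benzyl tetraphlorethol C, ring C hydroxyls free) | Oc1cc(Oc2c(OCc3ccccc3)cc(OCc3ccccc3)cc2OCc2ccccc2)cc(O)c1Oc1cc(OCc2ccccc2)c(Oc2cc(OCc3ccccc3)cc(OCc3ccccc3)c2)c(OCc2ccccc2)c1 | intermediate
23 | tetraphlorethol C, 2-{4-[4-(3,5-dihydroxyphenoxy)-3,5-dihydroxyphenoxy]-3,5-dihydroxyphenoxy}benzene-1,3,5-triol | Oc1cc(O)cc(Oc2c(O)cc(Oc3c(O)cc(Oc4c(O)cc(O)cc4O)cc3O)cc2O)c1 | target

**Count and risks**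

Total step count: 12. Longest linear sequence: 9 steps (8 to 23, steps 4 to 12); the ring D branch (steps 1 to 3) joins at step 10.

Steps most likely to fail:

Step 11. Lactonization through the C5 enolate oxygen may outrun carbon acylation from C6 without the 2-pyranone being reopened, or released methoxide may expel the ring D phenoxide from C3 by addition–elimination before the ring closes. The fallback takes ring C from an arene and builds the ether chain from the ring D end by copper-catalysed arylation and Dakin oxidation, the reactions of steps 7 and 2. It sets out from phenol 5. Commercial 4-bromo-2,6-difluorobenzaldehyde and benzyl alcohol (Cs2CO3, DMF, 80 °C, two SNAr displacements ortho to the formyl group) should give 2,6-bis(benzyloxy)-4-bromobenzaldehyde F1. Coupling of 5 with F1 under the conditions of step 7 should give 2,6-bis(benzyloxy)-4-[2,4,6-tris(benzyloxy)phenoxy]benzaldehyde F2, and Dakin oxidation as in step 2 the phenol 2,6-bis(benzyloxy)-4-[2,4,6-tris(benzyloxy)phenoxy]phenol F3. The same two operations with a second portion of F1 should give the three-ring aldehyde 2,6-bis(benzyloxy)-4-{2,6-bis(benzyloxy)-4-[2,4,6-tris(benzyloxy)phenoxy]phenoxy}benzaldehyde F4 and then the three-ring phenol 2,6-bis(benzyloxy)-4-{2,6-bis(benzyloxy)-4-[2,4,6-tris(benzyloxy)phenoxy]phenoxy}phenol F5. Coupling of F5 with bromide 12 should give nona-O-benzyl tetraphlorethol C F6, and hydrogenolysis under the conditions of step 12 comes back to the route at 23. In every coupling the phenol is the hindered partner and the bromide the unhindered one, the pairing already used in step 7.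

Step 10. The dienolate may deprotonate the Weinreb amide instead of adding to it, or may react through its α-carbon, so that little γ-acylated chain forms. The fallback replaces acylation by a vinylogous aldol addition and an oxidation. It sets out from 17 and 7. Reduction of 17 (LiAlH4, THF, −78 to 0 °C) should give {3,5-bis(benzyloxy)-4-[3,5-bis(benzyloxy)phenoxy]phenoxy}acetaldehyde F7. Addition of dienolate 18 to F7 at −78 °C, quenched cold with AcOH before the alkoxide can lactonize, should give racemic methyl (E)-6-{3,5-bis(benzyloxy)-4-[3,5-bis(benzyloxy)phenoxy]phenoxy}-5-hydroxy-3-[2,4,6-tris(benzyloxy)phenoxy]hex-2-enoate F8. Oxidation with Dess–Martin periodinane (NaHCO3, CH2Cl2, 0 °C to rt) comes back to the route at 20.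

Step 7. The doubly ortho-substituted, para-formyl phenoxide is a crowded and weak nucleophile, so the coupling may stall while the aryl bromide is slowly reduced and the aldehyde degrades in hot basic DMSO. The fallback changes the aryl partner and the coupling manifold to an oxidative Chan–Lam–Evans coupling at room temperature, which is known to tolerate 2,6-disubstituted phenols. It sets out from 11, which is treated with commercial [3,5-bis(benzyloxy)phenyl]boronic acid, Cu(OAc)2 (1 equiv), pyridine and 4 Å molecular sieves in CH2Cl2 under air, and comes back to the route at 13. This fallback makes no compound outside the route (F0).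

**Further compounds**

F1 | step 11 | 2,6-bis(benzyloxy)-4-bromobenzaldehyde | O=Cc1c(OCc2ccccc2)cc(Br)cc1OCc1ccccc1
F2 | step 11 | 2,6-bis(benzyloxy)-4-[2,4,6-tris(benzyloxy)phenoxy]benzaldehyde | O=Cc1c(OCc2ccccc2)cc(Oc2c(OCc3ccccc3)cc(OCc3ccccc3)cc2OCc2ccccc2)cc1OCc1ccccc1
F3 | step 11 | 2,6-bis(benzyloxy)-4-[2,4,6-tris(benzyloxy)phenoxy]phenol | Oc1c(OCc2ccccc2)cc(Oc2c(OCc3ccccc3)cc(OCc3ccccc3)cc2OCc2ccccc2)cc1OCc1ccccc1
F4 | step 11 | 2,6-bis(benzyloxy)-4-{2,6-bis(benzyloxy)-4-[2,4,6-tris(benzyloxy)phenoxy]phenoxy}benzaldehyde | O=Cc1c(OCc2ccccc2)cc(Oc2c(OCc3ccccc3)cc(Oc3c(OCc4ccccc4)cc(OCc4ccccc4)cc3OCc3ccccc3)cc2OCc2ccccc2)cc1OCc1ccccc1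
F5 | step 11 | 2,6-bis(benzyloxy)-4-{2,6-bis(benzyloxy)-4-[2,4,6-tris(benzyloxy)phenoxy]phenoxy}phenol | Oc1c(OCc2ccccc2)cc(Oc2c(OCc3ccccc3)cc(Oc3c(OCc4ccccc4)cc(OCc4ccccc4)cc3OCc3ccccc3)cc2OCc2ccccc2)cc1OCc1ccccc1
F6 | step 11 | nona-O-benzyl tetraphlorethol C | C(c1ccccc1)Oc1cc(OCc2ccccc2)cc(Oc2c(OCc3ccccc3)cc(Oc3c(OCc4ccccc4)cc(Oc4c(OCc5ccccc5)cc(OCc5ccccc5)cc4OCc4ccccc4)cc3OCc3ccccc3)cc2OCc2ccccc2)c1
F7 | step 10 | {3,5-bis(benzyloxy)-4-[3,5-bis(benzyloxy)phenoxy]phenoxy}acetaldehyde | O=CCOc1cc(OCc2ccccc2)c(Oc2cc(OCc3ccccc3)cc(OCc3ccccc3)c2)c(OCc2ccccc2)c1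
F8 | step 10 | methyl (E)-6-{3,5-bis(benzyloxy)-4-[3,5-bis(benzyloxy)phenoxy]phenoxy}-5-hydroxy-3-[2,4,6-tris(benzyloxy)phenoxy]hex-2-enoate (racemic) | COC(=O)/C=C(/Oc1c(OCc2ccccc2)cc(OCc2ccccc2)cc1OCc1ccccc1)CC(O)COc1cc(OCc2ccccc2)c(Oc2cc(OCc3ccccc3)cc(OCc3ccccc3)c2)c(OCc2ccccc2)c1
F0 | step 7 | none | none
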